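**Strategy.** The oxolane ring (O1, C2–C5) carries cis aryl groups at C2/C5 and cis methyl groups at C3/C4, each aryl trans to its neighbouring methyl; with identical arms the core is a meso unit. This is the exo,exo pattern of a cis-fused bicycle, so the two methyl carbons are tied as a temporary γ-lactone. A lactone-fused aryl cyclopropane (donor–acceptor) and O-benzylvanillin combine in a Lewis-acid [3+2] annulation that forms O1–C2 and C4–C5 at once and sets all four ring stereocentres; reduction of the lactone then releases both methyls. The meso bis-phenol is elaborated in two directions by SN2 with a lactate-derived keto tosylate and chelation-controlled reduction.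

Key step: step 5

Assumption: because the core with two identical arms is a meso unit, it is built from racemic and meso intermediates; the absolute configuration comes only from the (R)-lactate-derived arms.

**Step 1**
Reactants: 1 4-(benzyloxy)-3-methoxybenzaldehyde (O-benzylvanillin); 2 triethyl phosphonoacetate
Product: 3 ethyl (2E)-3-[4-(benzyloxy)-3-methoxyphenyl]prop-2-enoate
Conditions: NaH, THF, 0 °C → rt
Reagents that add atoms: none
Why: Horner–Wadsworth–Emmons olefination of an aromatic aldehyde with a stabilised phosphonate anion should give the (E)-cinnamate.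

**Step 2**
Reactants: 3 ethyl (2E)-3-[4-(benzyloxy)-3-methoxyphenyl]prop-2-enoate
Product: 4 (2E)-3-[4-(benzyloxy)-3-methoxyphenyl]prop-2-en-1-ol
Conditions: iBu2AlH, CH2Cl2, −78 °C; Rochelle salt work-up
Reagents that add atoms: none
Why: Low-temperature iBu2AlH reduction of an α,β-unsaturated ester is a 1,2-hydride addition that should give the (E)-allylic alcohol and leave the benzyl ether untouched.

**Step 3**
Reactants: 4 (2E)-3-[4-(benzyloxy)-3-methoxyphenyl]prop-2-en-1-ol
Product: 6 (2E)-3-[4-(benzyloxy)-3-methoxyphenyl]prop-2-en-1-yl diazoacetate, via cinnamyl bromoacetate 5 (not isolated)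
Conditions: BrCH2COBr, NaHCO3, MeCN, 0 °C; crude 5, then TsNHNHTs, DBU, THF, 0 °C
Reagents that add atoms: bromoacetyl bromide, BrCC(=O)Br; N,N'-ditosylhydrazine, Cc1ccc(cc1)S(=O)(=O)NNS(=O)(=O)c1ccc(C)cc1
Why: O-acylation followed by N-alkylation of N,N'-ditosylhydrazine and double sulfinate elimination (diazo formation under basic conditions) should give the allylic diazoacetate without exposing the electron-rich cinnamyl system to acid.

**Step 4**
Reactants: 6 (2E)-3-[4-(benzyloxy)-3-methoxyphenyl]prop-2-en-1-yl diazoacetate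
Product: 7 rac-(1R,5S,6S)-6-[4-(benzyloxy)-3-methoxyphenyl]-3-oxabicyclo[3.1.0]hexan-2-one (aryl exo)
Conditions: Rh2(OAc)4 (1 mol%), CH2Cl2, 40 °C, slow addition of 6
Reagents that add atoms: none
Why: Intramolecular metal-carbene cyclopropanation of an allylic diazoacetate is stereospecific, so the (E)-alkene should give the cis-fused lactone with the aryl group trans to both lactone carbons, as the racemate.

**Step 5**
Reactants: 7 rac-(1R,5S,6S)-6-[4-(benzyloxy)-3-methoxyphenyl]-3-oxabicyclo[3.1.0]hexan-2-one; 1 4-(benzyloxy)-3-methoxybenzaldehyde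
Product: 8 rac-(3aS,4R,6S,6aS)-4,6-bis[4-(benzyloxy)-3-methoxyphenyl]tetrahydro-1H,3H-furo[3,4-c]furan-1-one (cis-fused, both aryl groups exo)
Conditions: Me3SiOTf (0.3 equiv), 1 (2 equiv), 4 Å MS, CH2Cl2, −78 → −20 °C
Reagents that add atoms: none
Why: Lewis-acid formal [3+2] annulation of a donor–acceptor cyclopropane with an aldehyde, here with one ring-strained lactone acceptor and a strongly donating 4-alkoxy-3-methoxyphenyl group: O-silylation of the lactone polarises the C1–C6 bond, the aldehyde oxygen attacks benzylic C6 as that bond breaks (new O1–C2 bond of the oxolane), and the silyl ketene acetal so formed adds to the aryl oxocarbenium carbon (new C4–C5 bond), releasing Me3SiOTf. The oxolane ring closes by this 5-(enolexo)-endo-trig aldol-type attack, which is feasible because the electrophile is an oxocarbenium ion. The ring-fusion carbons C3a and C6a (later C3 and C4 of the oxolane) can only be cis, since a trans-fused bicyclo[3.3.0]octane is prohibitively strained; this fixes the future methyl groups cis, and C3a is carried over unchanged from the cyclopropane. The two benzylic centres are set in an envelope transition state with both aryl groups pseudo-equatorial on the convex face, i.e. cis to each other and trans to the lactone carbons, and because both benzylic C–O bonds ionise reversibly under the Lewis acid a kinetically formed endo-aryl epimer can revert and re-close. The step needs cleavage of the donor-to-acceptor bond C1–C6 and not C5–C6, which the push–pull polarisation secures, and capture of the benzylic cation by the aldehyde instead of elimination, which excess electron-rich aldehyde at low temperature should secure. Product 8 is racemic, which is immaterial because step 6 turns it into a meso compound.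

**Step 6**
Reactants: 8 rac-(3aS,4R,6S,6aS)-4,6-bis[4-(benzyloxy)-3-methoxyphenyl]tetrahydro-1H,3H-furo[3,4-c]furan-1-one
Product: 9 meso-[(2R,3S,4R,5S)-2,5-bis[4-(benzyloxy)-3-methoxyphenyl]oxolane-3,4-diyl]dimethanol
Conditions: LiAlH4, THF, 0 °C
Reagents that add atoms: none
Why: Hydride reduction of the γ-lactone to the 1,4-diol leaves the benzyl ethers and the ring stereocentres untouched, and the product is meso because both arms are now hydroxymethyl groups.

**Step 7**
Reactants: 9 meso-[(2R,3S,4R,5S)-2,5-bis[4-(benzyloxy)-3-methoxyphenyl]oxolane-3,4-diyl]dimethanol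
Product: 10 meso-[(2R,3S,4R,5S)-2,5-bis[4-(benzyloxy)-3-methoxyphenyl]oxolane-3,4-diyl]dimethanediyl bis(methanesulfonate)
Conditions: MsCl, Et3N, CH2Cl2, −20 °C
Reagents that add atoms: methanesulfonyl chloride, CS(=O)(=O)Cl
Why: Sulfene-type mesylation of primary alcohols is fast at low temperature, so both hydroxyl groups should be sulfonylated before a monomesylate can cyclise to a bicyclic ether.

**Step 8**
Reactants: 10 the bis(methanesulfonate)
Product: 11 meso-(2R,3R,4S,5S)-2,5-bis[4-(benzyloxy)-3-methoxyphenyl]-3,4-dimethyloxolane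
Conditions: LiEt3BH, THF, 0 °C → rt
Reagents that add atoms: none
Why: LiEt3BH displaces primary sulfonates by SN2 hydride delivery at carbon, converting both CH2OMs groups into the cis methyl groups without touching a stereocentre.

**Step 9**
Reactants: 11 meso-(2R,3R,4S,5S)-2,5-bis[4-(benzyloxy)-3-methoxyphenyl]-3,4-dimethyloxolane
Product: 12 meso-4,4'-[(2R,3R,4S,5S)-3,4-dimethyloxolane-2,5-diyl]bis(2-methoxyphenol)
Conditions: H2 (1 atm), 10% Pd/C, EtOAc–MeOH, rt
Reagents that add atoms: none
Why: Hydrogenolysis of aryl benzyl ethers at ambient pressure in neutral solvent is much faster than cleavage of the 2-aryloxolane C–O bonds and should release the meso bis-phenol.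

**Step 10**
Reactants: 13 methyl (R)-lactate; 14 (3,4-dimethoxyphenyl)magnesium bromide (THF solution)
Product: 16 (2R)-1-(3,4-dimethoxyphenyl)-2-hydroxypropan-1-one, via Weinreb amide 15 (not isolated)
Conditions: MeNH(OMe)·HCl, iPrMgCl, THF, −20 °C; then 14, −20 → 0 °C; aq. NH4Cl
Reagents that add atoms: N,O-dimethylhydroxylamine hydrochloride, CNOC.Cl (its atoms are present in 15 only)
Why: Magnesium-amide aminolysis of the ester to the Weinreb amide and Grignard addition to its chelated magnesium alkoxide stops at the ketone, and the α-stereocentre, masked as the alkoxide, should be retained.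

**Step 11**
Reactants: 16 (2R)-1-(3,4-dimethoxyphenyl)-2-hydroxypropan-1-one
Product: 17 (2R)-1-(3,4-dimethoxyphenyl)-1-oxopropan-2-yl 4-methylbenzenesulfonate
Conditions: TsCl, Et3N, DMAP (cat.), CH2Cl2, 0 °C
Reagents that add atoms: p-toluenesulfonyl chloride, Cc1ccc(cc1)S(=O)(=O)Cl
Why: O-sulfonylation of the secondary alcohol does not involve the stereocentre and gives the (R)-tosylate.

**Step 12**
Reactants: 12 meso-4,4'-[(2R,3R,4S,5S)-3,4-dimethyloxolane-2,5-diyl]bis(2-methoxyphenol); 17 (2R)-1-(3,4-dimethoxyphenyl)-1-oxopropan-2-yl 4-methylbenzenesulfonate (2.5 equiv)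
Product: 18 (2S,2'S)-2,2'-{[(2R,3R,4S,5S)-3,4-dimethyloxolane-2,5-diyl]bis[(2-methoxy-4,1-phenylene)oxy]}bis[1-(3,4-dimethoxyphenyl)propan-1-one]
Conditions: Cs2CO3, DMF, 0 °C → rt
Reagents that add atoms: none
Why: Two-directional Williamson-type SN2 displacement of the carbonyl-activated secondary tosylate by the phenoxides proceeds with inversion, turning each (R)-tosylate into an (S)-α-aryloxy ketone.

**Step 13**
Reactants: 18 the bis(α-aryloxy ketone)
Product: 19 (1R,2S)-1-(3,4-dimethoxyphenyl)-2-{4-[(2R,3R,4S,5S)-5-(4-{[(1R,2S)-1-(3,4-dimethoxyphenyl)-1-hydroxypropan-2-yl]oxy}-3-methoxyphenyl)-3,4-dimethyloxolan-2-yl]-2-methoxyphenoxy}propan-1-ol (target)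
Conditions: Zn(BH4)2, Et2O–THF, −20 → 0 °C; neutral work-up
Reagents that add atoms: none
Why: Chelation-controlled reduction (Cram chelate model): zinc bridges the carbonyl and α-aryloxy oxygens, helped by the ortho methoxy group, and hydride arrives from the face of the small α-hydrogen, which should set both carbinol centres (R) and give the erythro (1R,2S) arms.

**Compound list**
1 | 4-(benzyloxy)-3-methoxybenzaldehyde | COc1cc(C=O)ccc1OCc1ccccc1 | starting material
2 | triethyl phosphonoacetate | CCOC(=O)CP(=O)(OCC)OCC | starting material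
3 | ethyl (2E)-3-[4-(benzyloxy)-3-methoxyphenyl]prop-2-enoate | CCOC(=O)/C=C/c1ccc(OCc2ccccc2)c(OC)c1 | intermediate
4 | (2E)-3-[4-(benzyloxy)-3-methoxyphenyl]prop-2-en-1-ol | OC/C=C/c1ccc(OCc2ccccc2)c(OC)c1 | intermediate
5 | (2E)-3-[4-(benzyloxy)-3-methoxyphenyl]prop-2-en-1-yl bromoacetate | BrCC(=O)OC/C=C/c1ccc(OCc2ccccc2)c(OC)c1 | intermediate (not isolated)
6 | (2E)-3-[4-(benzyloxy)-3-methoxyphenyl]prop-2-en-1-yl diazoacetate | [N-]=[N+]=CC(=O)OC/C=C/c1ccc(OCc2ccccc2)c(OC)c1 | intermediate
7 | rac-(1R,5S,6S)-6-[4-(benzyloxy)-3-methoxyphenyl]-3-oxabicyclo[3.1.0]hexan-2-one | O=C1OC[C@H]2[C@H](c3ccc(OCc4ccccc4)c(OC)c3)[C@@H]12 | intermediate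
8 | rac-(3aS,4R,6S,6aS)-4,6-bis[4-(benzyloxy)-3-methoxyphenyl]tetrahydro-1H,3H-furo[3,4-c]furan-1-one | O=C1OC[C@@H]2[C@H]1[C@@H](c3ccc(OCc4ccccc4)c(OC)c3)O[C@H]2c3ccc(OCc4ccccc4)c(OC)c3 | intermediate
9 | meso-[(2R,3S,4R,5S)-2,5-bis[4-(benzyloxy)-3-methoxyphenyl]oxolane-3,4-diyl]dimethanol | COc1cc(ccc1OCc1ccccc1)[C@H]1O[C@@H](c2ccc(OCc3ccccc3)c(OC)c2)[C@H](CO)[C@@H]1CO | intermediate
10 | bis(methanesulfonate) of 9 | COc1cc(ccc1OCc1ccccc1)[C@H]1O[C@@H](c2ccc(OCc3ccccc3)c(OC)c2)[C@H](COS(C)(=O)=O)[C@@H]1COS(C)(=O)=O | intermediate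
11 | meso-(2R,3R,4S,5S)-2,5-bis[4-(benzyloxy)-3-methoxyphenyl]-3,4-dimethyloxolane | COc1cc(ccc1OCc1ccccc1)[C@H]1O[C@@H](c2ccc(OCc3ccccc3)c(OC)c2)[C@H](C)[C@@H]1C | intermediate
12 | meso-4,4'-[(2R,3R,4S,5S)-3,4-dimethyloxolane-2,5-diyl]bis(2-methoxyphenol) | COc1cc(ccc1O)[C@H]1O[C@@H](c2ccc(O)c(OC)c2)[C@H](C)[C@@H]1C | intermediate
13 | methyl (R)-lactate | C[C@@H](O)C(=O)OC | starting material
14 | (3,4-dimethoxyphenyl)magnesium bromide | COc1ccc([Mg]Br)cc1OC | starting material
15 | (2R)-2-hydroxy-N-methoxy-N-methylpropanamide (present as its chloromagnesium alkoxide) | C[C@@H](O)C(=O)N(C)OC | intermediate (not isolated)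
16 | (2R)-1-(3,4-dimethoxyphenyl)-2-hydroxypropan-1-one | C[C@@H](O)C(=O)c1ccc(OC)c(OC)c1 | intermediate
17 | (2R)-1-(3,4-dimethoxyphenyl)-1-oxopropan-2-yl 4-methylbenzenesulfonate | C[C@@H](OS(=O)(=O)c1ccc(C)cc1)C(=O)c1ccc(OC)c(OC)c1 | intermediate
18 | (2S,2'S)-2,2'-{[(2R,3R,4S,5S)-3,4-dimethyloxolane-2,5-diyl]bis[(2-methoxy-4,1-phenylene)oxy]}bis[1-(3,4-dimethoxyphenyl)propan-1-one] | COc1ccc(C(=O)[C@H](C)Oc2ccc([C@H]3O[C@@H](c4ccc(O[C@@H](C)C(=O)c5ccc(OC)c(OC)c5)c(OC)c4)[C@H](C)[C@@H]3C)cc2OC)cc1OC | intermediate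
19 | (1R,2S)-1-(3,4-dimethoxyphenyl)-2-{4-[(2R,3R,4S,5S)-5-(4-{[(1R,2S)-1-(3,4-dimethoxyphenyl)-1-hydroxypropan-2-yl]oxy}-3-methoxyphenyl)-3,4-dimethyloxolan-2-yl]-2-methoxyphenoxy}propan-1-ol | COc1ccc([C@@H](O)[C@H](C)Oc2ccc([C@H]3O[C@@H](c4ccc(O[C@@H](C)[C@H](O)c5ccc(OC)c(OC)c5)c(OC)c4)[C@H](C)[C@@H]3C)cc2OC)cc1OC | target

**Step count.** Total: 13 steps. Longest linear sequence: 11 steps (steps 1–9, 12, 13).

**Steps most likely to fail**

First, step 5. A single lactone carbonyl may not polarise the cyclopropane enough, so ring opening may stall, or the benzylic cation may be lost to elimination or arene alkylation before the aldehyde captures it. The fallback sets out from 4 and uses a 1,1-diacceptor cyclopropane, the class on which this aldehyde annulation is established. Alcohol 4 is acylated with methyl malonyl chloride (pyridine, CH2Cl2) to (2E)-3-[4-(benzyloxy)-3-methoxyphenyl]prop-2-en-1-yl methyl propanedioate F1. Diazo transfer (p-acetamidobenzenesulfonyl azide, Et3N, MeCN) gives the 2-diazopropanedioate F2. Intramolecular cyclopropanation (Rh2(OAc)4, ClCH2CH2Cl, 80 °C) gives methyl rac-6-exo-[4-(benzyloxy)-3-methoxyphenyl]-2-oxo-3-oxabicyclo[3.1.0]hexane-1-carboxylate F3. Annulation of F3 with 1 under Sn(OTf)2 catalysis (CH2Cl2, rt) gives the 6a-methoxycarbonyl derivative of 8 (cis-fused, aryl groups exo) F4. Krapcho demethoxycarbonylation (LiCl, wet DMSO, 140 °C), where protonation of the lactone enolate can only give the cis-fused bicycle, comes back to the route at 8.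

Second, step 12. Carbonate base may enolise the α-sulfonyloxy or α-aryloxy aryl ketone and erode the configuration next to the carbonyl, or cause E2 loss of tosylate to the aryl vinyl ketone. The fallback sets out from 12 and 16 and avoids base: a double Mitsunobu etherification (PPh3, DIAD, THF, 0 °C) joins the phenols to the carbinol carbon of 16 with inversion and comes back at 18; it makes no new compound (F0).

Third, step 13. The aryloxy oxygen is a weak donor, so chelation to zinc may be incomplete and the Felkin–Anh pathway may compete, giving poor facial selectivity at one or both carbonyls. The fallback sets out from 12 and forms the carbinol centres by C–C bond formation instead. Lactate 13 is tosylated (TsCl, pyridine) to methyl (2R)-2-(tosyloxy)propanoate F5. Bis-phenol 12 is alkylated with F5 (K2CO3, MeCN, inversion) to the dimethyl (2S,2'S)-bis(2-aryloxypropanoate) F6. iBu2AlH (toluene, −78 °C) gives the (2S,2'S)-bis(2-aryloxypropanal) F7, used crude. Addition of (3,4-dimethoxyphenyl)titanium triisopropoxide (from 14 and ClTi(OiPr)3, THF, −78 °C), a non-chelating reagent, should follow the Felkin–Anh course anti to the aryloxy group and give the erythro (1R,2S) arms, coming back at 19.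

**Further compounds**
F1 | step 5 | (2E)-3-[4-(benzyloxy)-3-methoxyphenyl]prop-2-en-1-yl methyl propanedioate | COC(=O)CC(=O)OC/C=C/c1ccc(OCc2ccccc2)c(OC)c1
F2 | step 5 | (2E)-3-[4-(benzyloxy)-3-methoxyphenyl]prop-2-en-1-yl methyl 2-diazopropanedioate | COC(=O)C(=[N+]=[N-])C(=O)OC/C=C/c1ccc(OCc2ccccc2)c(OC)c1
F3 | step 5 | methyl rac-6-exo-[4-(benzyloxy)-3-methoxyphenyl]-2-oxo-3-oxabicyclo[3.1.0]hexane-1-carboxylate | O=C1OC[C@H]2[C@H](c3ccc(OCc4ccccc4)c(OC)c3)[C@@]12C(=O)OC
F4 | step 5 | 6a-methoxycarbonyl derivative of 8 (cis-fused, aryl groups exo, racemic) | O=C1OC[C@@H]2[C@@]1(C(=O)OC)[C@@H](c3ccc(OCc4ccccc4)c(OC)c3)O[C@H]2c3ccc(OCc4ccccc4)c(OC)c3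
F0 | step 12 | none | none
F5 | step 13 | methyl (2R)-2-(tosyloxy)propanoate | C[C@@H](OS(=O)(=O)c1ccc(C)cc1)C(=O)OC
F6 | step 13 | dimethyl (2S,2'S)-2,2'-{[(2R,3R,4S,5S)-3,4-dimethyloxolane-2,5-diyl]bis[(2-methoxy-4,1-phenylene)oxy]}dipropanoate | COC(=O)[C@H](C)Oc1ccc([C@H]2O[C@@H](c3ccc(O[C@@H](C)C(=O)OC)c(OC)c3)[C@H](C)[C@@H]2C)cc1OC
F7 | step 13 | (2S,2'S)-2,2'-{[(2R,3R,4S,5S)-3,4-dimethyloxolane-2,5-diyl]bis[(2-methoxy-4,1-phenylene)oxy]}dipropanal | O=C[C@H](C)Oc1ccc([C@H]2O[C@@H](c3ccc(O[C@@H](C)C=O)c(OC)c3)[C@H](C)[C@@H]2C)cc1OC
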